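The winter and noon runs charge different amounts of X, 1.5 equiv against 2.4 equiv, yet at 0.500 h they read 89.9% and 89.6%, and both fall toward the level where the dawn run also ends.

| setting | winter | noon | dawn | flask |
|---|---|---|---|---|
| L | 0.20 M | 0.20 M | 0.10 M | 0.20 M |
| X | 1.5 equiv | 2.4 equiv | 1.1 equiv | 1.10 equiv |
| remark | run made earlier | run made earlier | run made earlier |  |
| time |  |  |  | 10 h |

| run | time / h | Q / % |
|---|---|---|
| winter | 0.133 | 79.4 |
| winter | 0.250 | 93.8 |
| winter | 0.500 | 89.9 |
| winter | 1.33 | 81.5 |
| winter | 2.50 | 78.8 |
| winter | 6.00 | 77.2 |
| winter | 12.0 | 77.9 |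
| noon | 0.133 | 98.7 |
| noon | 0.250 | 94.1 |
| noon | 0.500 | 89.6 |
| noon | 1.33 | 80.5 |
| noon | 2.50 | 78.1 |
| noon | 6.00 | 79.3 |
| noon | 12.0 | 78.0 |
| dawn | 0.133 | 0 |
| dawn | 0.417 | 26.3 |
| dawn | 1.33 | 79.4 |
| dawn | 4.00 | 79.2 |
| dawn | 12.0 | 78.9 |

(readings scatter by 0.5 percentage points)

1. the moment within 10 h at which there is most Q
2. the amount of Q, in percent of the L charged, at that time
3. earliest time at which at least nineteen twentieths of that best amount are there
4. latest time at which they still are



The last readings give the end share, the fraction of converted L that stays Q: 78.3%. Taking the winter fall toward it as exponential, two readings give a relaxation rate of 1.45 h⁻¹.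

The dawn run reads 0% at 0.133 h and then climbs, so I take Q to speed its own formation, with a rate in L, X and Q together. In fractions of the charge, such a rate runs on a clock that goes with the square of the concentration charged. The flask has the equivalents of the dawn run at twice its concentration of L, so completion by 1.33 h there moves to 0.333 h in the flask.

My one number is N = 0.483, the relaxation times that pass while the flask fills. Integrating the relaxation, Q made at the very start would stand at 91.7% by then. Q made later has relaxed less and stands higher, while L still unconverted lowers the amount, so this is an estimate and no bound, and I expect a peak of about that size near 0.333 h. The dawn run tests the reckoning: its figure at 1.33 h is 81.4%, higher than its reading of 79.4%, so one number is not enough for a bound. N gives an estimate and no curve, so I commit to no window.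

The forecast gives 88% at 0.33 h, open from 0.24 h to 1 h: “Relaxation during formation trims the peak”.

The flask gives 89.2% at 0.408 h, open from 0.252 h to 0.880 h, which is below my 91.7% and later than my 0.333 h; at 0.408 h the flask still holds L 3.50%.

    L + X + Q → 2 Q (k = 22.0 L² mol⁻² min⁻¹)
    L + X → Q (k = 0.00300 L mol⁻¹ min⁻¹)
    L → G (k = 2.40 × 10⁻⁴ min⁻¹)
    Q ⇌ J (K = 0.270, k = 0.00600 min⁻¹)

The relaxation half-life of Q and J, 0.409 h, is short against the 10 h allowed. At that time the flask holds Q 78.5% and J 21.2%, beside my end share of 78.3%. In the neighbour flask with 0.660 equiv of X, the end share predicts 51.7% of Q at the end. That flask computes to 52.0%, with X the limiting reagent at 0% left.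

The readings were computed for substances that don't exist, and the scatter is random.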